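Red was charged with more reagent per substrate than ochre, 1.90 against 1.27, and its last reading showed less substrate, 12 % against 26 %.

| flask | substrate | reagent | scavenger | remark | time |
|---|---|---|---|---|---|
| red | 0.10 M | 0.19 M | 0.10 M | run made earlier |  |
| ochre | 0.15 M | 0.19 M | 0.10 M | run made earlier |  |
| summer | 0.20 M | 0.190 M | 0.100 M |  | 6.0 h |
| autumn | 0.20 M | 0.190 M | 0.100 M |  | 10 h |
| spring | 0.20 M | 0.190 M | 0.100 M |  | 15 h |

| run | time / h | substrate / % | tetra adduct / % | single product / % | triple product / % | double product / % |
|---|---|---|---|---|---|---|
| red | 0.250 | 42 | 7 | 43 | 5 | 6 |
| red | 0.667 | 23 | 13 | 40 | 6 | 8 |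
| red | 1.33 | 16 | 23 | 41 | 10 | 13 |
| red | 2.00 | 16 | 23 | 40 | 13 | 10 |
| red | 3.00 | 15 | 23 | 35 | 11 | 8 |
| red | 4.00 | 12 | 23 | 40 | 12 | 10 |
| ochre | 0.250 | 45 | 2 | 42 | 5 | 8 |
| ochre | 0.500 | 35 | 3 | 40 | 7 | 7 |
| ochre | 0.833 | 30 | 10 | 45 | 7 | 11 |
| ochre | 1.33 | 29 | 12 | 46 | 8 | 12 |
| ochre | 2.00 | 26 | 9 | 43 | 8 | 15 |
| ochre | 4.00 | 26 | 8 | 46 | 10 | 13 |

(readings scatter by 2 percentage points)



- which of these there is most of at the end, counted by the substrate in it, summer (triple product / substrate / double product / single product)
- which of these there is most of at the end, counted by the substrate in it, autumn (triple product / substrate / double product / single product)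
- which of these there is most of at the end, counted by the substrate in it, spring (triple product / substrate / double product / single product)
- how much there is at the end of the one of these that leads, in percent of the substrate charged: summer
- how much there is at the end of the one of these that leads, in percent of the substrate charged: autumn
- how much there is at the end of the one of these that leads, in percent of the substrate charged: spring

I read the two tables row against row. Red's single product read 40 % at 2.00 h and 40 % at 4.00 h, so I took that run as flat by its last row. Next I counted reagent units in each product: 1 in single product, 2 in double, 3 in triple and 4 in tetra adduct. Weighting the last row of red this way gave 1.88 units per substrate, against 1.90 charged. Ochre's last row gave 1.34, against 1.27 charged. With 2 percentage points of scatter on each reading, I took each pair as equal, which made reagent the limiting reagent in both runs.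

For the new recipe the same ratio came to 0.950, and I carried it on as the reagent budget, the reagent charged per substrate charged. My reckoning was that the weighted products in summer, autumn and spring would sum to 0.950. A budget under 1 also meant that at least 5.00 % of the substrate stayed unconverted.

The forecast named single product at 46 % for each of the times: “The runs stop on their own.”

Spring gave single product at 43.2 %, the same as summer's 43.2 % and autumn's 43.2 %.

    scavenger + released group → scavenged by-product (k = 0.00210 M⁻¹ s⁻¹)
    reagent + double product → triple product + released group (k = 0.0160 M⁻¹ s⁻¹)
    reagent + triple product → tetra adduct + released group (k = 0.0190 M⁻¹ s⁻¹)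
    substrate + reagent → single product + released group (k = 0.00710 M⁻¹ s⁻¹)
    reagent + released group ⇌ idle adduct, settled at all times (K = 1.10 M⁻¹)
    reagent + single product → double product + released group (k = 0.00480 M⁻¹ s⁻¹)

Left ten times as long, spring still held 43.2 % of single product, with 0 % of its reagent free. At 15.0 h spring's weighted products summed to 0.950, against the budget of 0.950. A neighbouring flask, like spring but charged with 0.048 M of reagent, had a budget of 0.240. It ended with 78 % of its substrate left and 20.1 % of single product, and its weighted products summed to 0.240.

(Readings and results come from a simulation from invented constants.)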